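**Strategy.** The route rests on cutting the C-1″–C-2″ bond of the oxepine (ring E). The CH2 on C-3 of the pyranone (ring C) is an allylic, vinylogous α-halomethyl-enone electrophile, and the O-bearing methine lies α to the carbinol carbon, which can be carried as an acyl group. A fully assembled 3-(bromomethyl)pyranoflavone whose ring B oxygen O-2′ carries an aryloxyacetyl (S)-4-benzyloxazolidinone is therefore closed by intramolecular Evans glycolate alkylation. One operation forms ring E by C–C bond formation and sets the only stereocentre (R). Methanolysis, Lewis-acid dealkylation and double methyl Grignard addition then deliver the dimethylcarbinol.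

Key step: step 11

Remarks: flavone numbering is used throughout. Ring A is the benzo ring, ring C the 4-pyranone, ring B the 2-aryl ring, ring D the dimethylpyran on C-7/C-8, ring E the oxepine. C-1″ is the CH2 on C-3, C-2″ the O–CH carbon, C-3″ the carbinol carbon. The stereocentre of the target is read as (R). All compounds marked "starting material" are taken to be commercial.

Step 1
Reactants: 1 2,4-dihydroxy-6-methoxyacetophenone; 2 3-methylbut-2-enal
Product: 4 1-(5-hydroxy-7-methoxy-2,2-dimethyl-2H-chromen-6-yl)ethan-1-one, via ortho-quinone methide 3 (not isolated)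
Conditions: ethylenediammonium diacetate (10 mol%), xylene, 140 °C
Reagents that add atoms: 3-methylbut-2-enal (2), CC(C)=CC=O
Why: Domino Knoevenagel condensation/oxa-6π electrocyclisation (phenol chromenylation): C-3 of 1, flanked by both hydroxyls, should condense with the enal, and dienone 3 should close through the non-chelated 4-oxygen, leaving the acetyl-chelated hydroxyl free next to the new ring D.

Step 2
Reactants: 5 2,4-dihydroxybenzaldehyde; 6 chloromethyl methyl ether
Product: 7 2-hydroxy-4-(methoxymethoxy)benzaldehyde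
Conditions: MOMCl (1.05 equiv), K2CO3, acetone, 0 °C → rt
Reagents that add atoms: chloromethyl methyl ether (6), COCCl
Why: Williamson-type etherification; the 2-hydroxyl is hydrogen-bonded to the aldehyde, so the more acidic 4-hydroxyl should react selectively.

Step 3
Reactants: 7 2-hydroxy-4-(methoxymethoxy)benzaldehyde; 8 allyl bromide
Product: 9 2-(allyloxy)-4-(methoxymethoxy)benzaldehyde
Conditions: allyl bromide, K2CO3, DMF, 60 °C
Reagents that add atoms: allyl bromide (8), C=CCBr
Why: Williamson ether synthesis on the remaining chelated phenol under more forcing conditions; the allyl group is the temporary mask for O-2′.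

Step 4
Reactants: 4 1-(5-hydroxy-7-methoxy-2,2-dimethyl-2H-chromen-6-yl)ethan-1-one; 9 2-(allyloxy)-4-(methoxymethoxy)benzaldehyde
Product: 10 (E)-3-[2-(allyloxy)-4-(methoxymethoxy)phenyl]-1-(5-hydroxy-7-methoxy-2,2-dimethyl-2H-chromen-6-yl)prop-2-en-1-one
Conditions: KOH (aq. 50%), EtOH, rt
Reagents that add atoms: none
Why: Claisen–Schmidt aldol condensation; dehydration should give the (E)-enone, and the MOM, allyl, methyl and ring D ethers are base-stable.

Step 5
Reactants: 10 the 2′-hydroxychalcone
Product: 12 2-[2-(allyloxy)-4-(methoxymethoxy)phenyl]-5-methoxy-8,8-dimethyl-4H,8H-pyrano[2,3-h]chromen-4-one, via flavanone 11 (not isolated)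
Conditions: DDQ (2.5 equiv), 1,4-dioxane, reflux
Reagents that add atoms: none
Why: DDQ cyclodehydrogenation of a 2′-hydroxychalcone: oxa-Michael closure through the only free phenol (the one next to ring D, the other ortho oxygen being methylated) fixes the angular fusion, and hydride abstraction from benzylic C-2 of flavanone 11 should give the flavone.

Step 6
Reactants: 12 the 3-unsubstituted flavone; 13 formaldehyde
Product: 15 2-[2-(allyloxy)-4-(methoxymethoxy)phenyl]-3-(hydroxymethyl)-5-methoxy-8,8-dimethyl-4H,8H-pyrano[2,3-h]chromen-4-one, via 3-lithioflavone 14 (not isolated)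
Conditions: LiN(iPr)2 (1.3 equiv), THF, −78 °C; then CH2O (gas, from cracked paraformaldehyde), −78 → −30 °C; aq. NH4Cl
Reagents that add atoms: formaldehyde (13), C=O
Why: Directed lithiation/hydroxymethylation: LiN(iPr)2 should remove the C-3 proton, the only vinylic C–H α to the ring C carbonyl, and the vinyllithium should add to monomeric formaldehyde to install C-1″.

Step 7
Reactants: 15 the 3-(hydroxymethyl)flavone allyl ether
Product: 16 3-(hydroxymethyl)-2-[2-hydroxy-4-(methoxymethoxy)phenyl]-5-methoxy-8,8-dimethyl-4H,8H-pyrano[2,3-h]chromen-4-one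
Conditions: Pd(PPh3)4 (5 mol%), morpholine (3 equiv), THF, rt
Reagents that add atoms: none
Why: Tsuji–Trost deallylation: zerovalent palladium ionises the allyl aryl ether to a π-allyl complex that morpholine traps, freeing only the 2′-hydroxyl while the MOM, methyl and ring D ethers remain.

Step 8
Reactants: 17 (S)-4-benzyl-2-oxazolidinone; 18 bromoacetyl bromide
Product: 20 (S)-4-benzyl-3-(bromoacetyl)oxazolidin-2-one, via N-lithiooxazolidinone 19 (not isolated)
Conditions: n-BuLi (1.0 equiv), THF, −78 °C; then BrCH2COBr, −78 → 0 °C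
Reagents that add atoms: bromoacetyl bromide (18), BrCC(Br)=O
Why: N-acylation of the lithiated oxazolidinone by the acid bromide, which is far more electrophilic than the alkyl bromide terminus.

Step 9
Reactants: 16 the 2′-hydroxy-3-(hydroxymethyl)flavone; 20 (S)-4-benzyl-3-(bromoacetyl)oxazolidin-2-one
Product: 21 (S)-4-benzyl-3-{[2-(3-(hydroxymethyl)-5-methoxy-8,8-dimethyl-4-oxo-4H,8H-pyrano[2,3-h]chromen-2-yl)-5-(methoxymethoxy)phenoxy]acetyl}oxazolidin-2-one
Conditions: K2CO3, acetone, rt
Reagents that add atoms: none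
Why: Williamson ether synthesis: the 2′-phenoxide should displace the α-bromide of the imide (SN2 at an α-halo carbonyl), whereas the primary alcohol is not deprotonated by K2CO3.

Step 10
Reactants: 21 the aryloxyacetyl imide alcohol; 22 carbon tetrabromide
Product: 23 (S)-4-benzyl-3-{[2-(3-(bromomethyl)-5-methoxy-8,8-dimethyl-4-oxo-4H,8H-pyrano[2,3-h]chromen-2-yl)-5-(methoxymethoxy)phenoxy]acetyl}oxazolidin-2-one
Conditions: CBr4, PPh3, CH2Cl2, 0 °C
Reagents that add atoms: carbon tetrabromide (22), BrC(Br)(Br)Br
Why: Appel reaction: the primary allylic alcohol is converted to the bromide under neutral conditions that the imide, the MOM acetal and ring D tolerate.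

Step 11
Reactants: 23 the 3-(bromomethyl)flavone aryloxyacetyl imide
Product: 25 ring E imide (oxepine closed between C-3 and O-2′; (R) at C-2″ which carries the N-acyl (S)-4-benzyloxazolidin-2-one; 5-OMe; 4′-OMOM), via sodium (Z)-enolate 24 (not isolated)
Conditions: NaN(SiMe3)2 (1.05 equiv), THF, −78 → −45 °C; aq. NH4Cl
Reagents that add atoms: none
Why: NaN(SiMe3)2 should deprotonate the aryloxyacetyl imide to the sodium-chelated (Z)-enolate 24, whose α-carbon (the future C-2″) displaces bromide from C-1″ in an intramolecular SN2 reaction. The closest known reaction type is the Evans asymmetric alkylation of N-glycolyl oxazolidinones with allylic halides, here run intramolecularly. Ring E is closed in the 7-exo-tet mode, the leaving group lying outside the forming ring. The new stereocentre C-2″ is controlled by the auxiliary: its benzyl group shields one face of the chelated (Z)-enolate, so C-1″ should bond to the opposite face, which for the (S)-auxiliary corresponds to (R) (aryloxy > acyl > CH2 > H). The step needs C-alkylation at the CH2 in preference to 5-exo conjugate addition of the enolate to C-2 of ring C. This is secured by the unhindered, allylically activated primary bromide, by C-2 being fully substituted and deactivated by the ring oxygen and the 4′-alkoxyaryl donor, and by the all-sp2 tether (O-2′, C-2′, C-1′, C-2, C-3) that holds C-1″ within reach of the enolate carbon.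

Step 12
Reactants: 25 the ring E imide; 26 methanol
Product: 27 ring E methyl ester ((R) at C-2″ which carries CO2Me; 5-OMe; 4′-OMOM)
Conditions: Sm(OTf)3 (10 mol%), MeOH/THF, rt
Reagents that add atoms: methanol (26), CO
Why: Lewis-acid-catalysed methanolysis of the N-acyl oxazolidinone: Sm(OTf)3 activates the exocyclic imide carbonyl by chelation, so methanol cleaves it without base, which should spare the α-aryloxy stereocentre and return the auxiliary.

Step 13
Reactants: 27 the ring E methyl ester
Product: 28 ring E methyl ester diphenol ((R) at C-2″; 5-OH; 4′-OH)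
Conditions: BCl3 (4 equiv), CH2Cl2, −78 → −10 °C; aq. NaHCO3
Reagents that add atoms: none
Why: Lewis-acid ether cleavage: BCl3 chelated between the C-4 carbonyl and the peri 5-methoxy oxygen should cleave that methyl ether selectively and also the MOM acetal, while the non-chelated ring D and ring E ethers and the ester are expected to survive at low temperature.

Step 14
Reactants: 28 the ring E methyl ester diphenol; 29 methylmagnesium bromide
Product: 31 target CNP0329736.1 ((R)-configured 2-hydroxypropan-2-yl oxepinopyranoflavone), via methyl ketone 30 (not isolated)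
Conditions: MeMgBr (6 equiv), THF, −40 → 0 °C; aq. NH4Cl
Reagents that add atoms: methylmagnesium bromide (29), C[Mg]Br
Why: Double Grignard addition to the ester via ketone 30: the first two equivalents deprotonate both phenols, turning the 5-oxido-4-pyranone into a chelated vinylogous carboxylate that resists addition, so only the chelation-activated α-aryloxy ester should react, and C-2″ is not touched.

**Compound list**

1 | 2,4-dihydroxy-6-methoxyacetophenone | CC(=O)c1c(O)cc(O)cc1OC | starting material
2 | 3-methylbut-2-enal | CC(C)=CC=O | starting material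
3 | ortho-quinone methide from condensation at C-3 of 1 (not isolated) | CC(=O)C1=C(O)C(=CC=C(C)C)C(=O)C=C1OC | intermediate
4 | 1-(5-hydroxy-7-methoxy-2,2-dimethyl-2H-chromen-6-yl)ethan-1-one | CC(=O)c1c(OC)cc2OC(C)(C)C=Cc2c1O | intermediate
5 | 2,4-dihydroxybenzaldehyde | O=Cc1ccc(O)cc1O | starting material
6 | chloromethyl methyl ether | COCCl | starting material
7 | 2-hydroxy-4-(methoxymethoxy)benzaldehyde | COCOc1ccc(C=O)c(O)c1 | intermediate
8 | allyl bromide | C=CCBr | starting material
9 | 2-(allyloxy)-4-(methoxymethoxy)benzaldehyde | COCOc1ccc(C=O)c(OCC=C)c1 | intermediate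
10 | (E)-3-[2-(allyloxy)-4-(methoxymethoxy)phenyl]-1-(5-hydroxy-7-methoxy-2,2-dimethyl-2H-chromen-6-yl)prop-2-en-1-one | COc1cc2OC(C)(C)C=Cc2c(O)c1C(=O)/C=C/c1ccc(OCOC)cc1OCC=C | intermediate
11 | racemic 2-[2-(allyloxy)-4-(methoxymethoxy)phenyl]-5-methoxy-8,8-dimethyl-2,3-dihydro-4H,8H-pyrano[2,3-h]chromen-4-one (flavanone; not isolated) | COc1cc2OC(C)(C)C=Cc2c2OC(CC(=O)c12)c1ccc(OCOC)cc1OCC=C | intermediate
12 | 2-[2-(allyloxy)-4-(methoxymethoxy)phenyl]-5-methoxy-8,8-dimethyl-4H,8H-pyrano[2,3-h]chromen-4-one | COc1cc2OC(C)(C)C=Cc2c2oc(cc(=O)c12)-c1ccc(OCOC)cc1OCC=C | intermediate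
13 | formaldehyde | C=O | starting material
14 | 3-lithio derivative of 12 (not isolated) | COc1cc2OC(C)(C)C=Cc2c2oc(c([Li])c(=O)c12)-c1ccc(OCOC)cc1OCC=C | intermediate
15 | 2-[2-(allyloxy)-4-(methoxymethoxy)phenyl]-3-(hydroxymethyl)-5-methoxy-8,8-dimethyl-4H,8H-pyrano[2,3-h]chromen-4-one | COc1cc2OC(C)(C)C=Cc2c2oc(c(CO)c(=O)c12)-c1ccc(OCOC)cc1OCC=C | intermediate
16 | 3-(hydroxymethyl)-2-[2-hydroxy-4-(methoxymethoxy)phenyl]-5-methoxy-8,8-dimethyl-4H,8H-pyrano[2,3-h]chromen-4-one | COc1cc2OC(C)(C)C=Cc2c2oc(c(CO)c(=O)c12)-c1ccc(OCOC)cc1O | intermediate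
17 | (S)-4-benzyl-2-oxazolidinone | O=C1N[C@@H](Cc2ccccc2)CO1 | starting material
18 | bromoacetyl bromide | BrCC(Br)=O | starting material
19 | N-lithio-(S)-4-benzyl-2-oxazolidinone (not isolated) | [Li]N1[C@@H](Cc2ccccc2)COC1=O | intermediate
20 | (S)-4-benzyl-3-(bromoacetyl)oxazolidin-2-one | BrCC(=O)N1[C@@H](Cc2ccccc2)COC1=O | intermediate
21 | (S)-4-benzyl-3-{[2-(3-(hydroxymethyl)-5-methoxy-8,8-dimethyl-4-oxo-4H,8H-pyrano[2,3-h]chromen-2-yl)-5-(methoxymethoxy)phenoxy]acetyl}oxazolidin-2-one | COc1cc2OC(C)(C)C=Cc2c2oc(c(CO)c(=O)c12)-c1ccc(OCOC)cc1OCC(=O)N1[C@@H](Cc2ccccc2)COC1=O | intermediate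
22 | carbon tetrabromide | BrC(Br)(Br)Br | starting material
23 | (S)-4-benzyl-3-{[2-(3-(bromomethyl)-5-methoxy-8,8-dimethyl-4-oxo-4H,8H-pyrano[2,3-h]chromen-2-yl)-5-(methoxymethoxy)phenoxy]acetyl}oxazolidin-2-one | COc1cc2OC(C)(C)C=Cc2c2oc(c(CBr)c(=O)c12)-c1ccc(OCOC)cc1OCC(=O)N1[C@@H](Cc2ccccc2)COC1=O | intermediate
24 | sodium (Z)-enolate of 23 (not isolated) | COc1cc2OC(C)(C)C=Cc2c2oc(c(CBr)c(=O)c12)-c1ccc(OCOC)cc1O/C=C(\[O-])N1[C@@H](Cc2ccccc2)COC1=O.[Na+] | intermediate
25 | ring E imide: oxepine closed, (R) at C-2″ bearing the N-acyl (S)-4-benzyloxazolidin-2-one, 5-OMe, 4′-OMOM | CC1(C)C=Cc2c(cc(OC)c3c(=O)c4c(oc23)-c2ccc(OCOC)cc2O[C@@H](C(=O)N2[C@@H](Cc5ccccc5)COC2=O)C4)O1 | intermediate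
26 | methanol | CO | starting material
27 | ring E methyl ester: (R) at C-2″ bearing CO2Me, 5-OMe, 4′-OMOM | CC1(C)C=Cc2c(cc(OC)c3c(=O)c4c(oc23)-c2ccc(OCOC)cc2O[C@@H](C(=O)OC)C4)O1 | intermediate
28 | ring E methyl ester diphenol: (R) at C-2″, 5-OH, 4′-OH | CC1(C)C=Cc2c(cc(O)c3c(=O)c4c(oc23)-c2ccc(O)cc2O[C@@H](C(=O)OC)C4)O1 | intermediate
29 | methylmagnesium bromide | C[Mg]Br | starting material
30 | methyl ketone (acetyl on C-2″) as its bis(bromomagnesium) phenoxide (not isolated) | CC1(C)C=Cc2c(cc(O[Mg]Br)c3c(=O)c4c(oc23)-c2ccc(O[Mg]Br)cc2O[C@@H](C(C)=O)C4)O1 | intermediate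
31 | target CNP0329736.1: (R) at C-2″ bearing 2-hydroxypropan-2-yl, 5-OH, 4′-OH | CC1(C)C=Cc2c(cc(O)c3c(=O)c4c(oc23)-c2ccc(O)cc2O[C@@H](C(C)(C)O)C4)O1 | target

**Step count.** Total: 14 steps. Longest linear sequence: 12 steps (2, 3, 4, 5, 6, 7, 9, 10, 11, 12, 13, 14, from compound 5).

**Steps most likely to fail**

1. Step 11 (ring E closure). The sodium glycolate enolate may break down, or add in a 5-exo conjugate sense to C-2 of ring C, before the slower seven-membered closure takes place. The tether may also force C-1″ toward the shielded enolate face and erode facial selectivity. Fallback: the ring is closed without the auxiliary through a more robust ester enolate and the stereocentre is secured by resolution. It sets out from 16. Alkylation of the 2′-hydroxyl with methyl bromoacetate (K2CO3, acetone) should give the methyl aryloxyacetate F1. Appel bromination (CBr4, PPh3) should give the bromide F2. The potassium ester enolate (KN(SiMe3)2, THF, −78 → 0 °C), which tolerates the higher temperature a seven-membered closure may need, should close ring E to the racemic methyl ester F3. Preparative HPLC on a chiral stationary phase then separates the (R)-ester, which is 27, from the (S)-ester F4. The route is rejoined at 27.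

2. Step 6 (C-3 hydroxymethylation). The 3-lithiated pyranone may fragment by β-elimination of the ring A phenoxide, the base may deprotonate other sites (the allylic O–CH2 or ring positions), or formaldehyde may oligomerise faster than it is captured. Fallback: C-1″ is introduced by an aldol reaction at the flavanone oxidation level. It sets out from 10. NaOAc in refluxing EtOH should give flavanone 11, now isolated. Base-catalysed aldol addition to aqueous formaldehyde (K2CO3 cat., THF/H2O, rt) should give the racemic 3-(hydroxymethyl)flavanone F5. DDQ in refluxing dioxane should then dehydrogenate C-2/C-3. The route is rejoined at 15.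

3. Step 5 (flavone formation). The oxidation may stall at the flavanone, the phenol may close in the 5-exo sense to give the aurone, or DDQ may attack the allyl ether. Fallback: the pyranone is built by a Baker–Venkataraman sequence. It sets out from 9 and 4. Pinnick oxidation of 9 (NaClO2, NaH2PO4, 2-methyl-2-butene) should give 2-(allyloxy)-4-(methoxymethoxy)benzoic acid F6. Esterification with the phenol of 4 (EDCI, DMAP, CH2Cl2) should give the aryl ester F7. LiN(SiMe3)2 (THF, −78 → −10 °C) should effect the acyl shift to the 1,3-diketone F8. Cyclodehydration (TsOH cat., dry toluene, 60 °C, molecular sieves) closes ring C. The route is rejoined at 12.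

**Further compounds**

F1 | step 11 | methyl {2-[3-(hydroxymethyl)-5-methoxy-8,8-dimethyl-4-oxo-4H,8H-pyrano[2,3-h]chromen-2-yl]-5-(methoxymethoxy)phenoxy}acetate | COc1cc2OC(C)(C)C=Cc2c2oc(c(CO)c(=O)c12)-c1ccc(OCOC)cc1OCC(=O)OC
F2 | step 11 | methyl {2-[3-(bromomethyl)-5-methoxy-8,8-dimethyl-4-oxo-4H,8H-pyrano[2,3-h]chromen-2-yl]-5-(methoxymethoxy)phenoxy}acetate | COc1cc2OC(C)(C)C=Cc2c2oc(c(CBr)c(=O)c12)-c1ccc(OCOC)cc1OCC(=O)OC
F3 | step 11 | racemic ring E methyl ester (racemate of 27) | CC1(C)C=Cc2c(cc(OC)c3c(=O)c4c(oc23)-c2ccc(OCOC)cc2OC(C(=O)OC)C4)O1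
F4 | step 11 | (S)-enantiomer of ring E methyl ester 27 | CC1(C)C=Cc2c(cc(OC)c3c(=O)c4c(oc23)-c2ccc(OCOC)cc2O[C@H](C(=O)OC)C4)O1
F5 | step 6 | racemic 2-[2-(allyloxy)-4-(methoxymethoxy)phenyl]-3-(hydroxymethyl)-5-methoxy-8,8-dimethyl-2,3-dihydro-4H,8H-pyrano[2,3-h]chromen-4-one | COc1cc2OC(C)(C)C=Cc2c2OC(C(CO)C(=O)c12)c1ccc(OCOC)cc1OCC=C
F6 | step 5 | 2-(allyloxy)-4-(methoxymethoxy)benzoic acid | COCOc1ccc(C(=O)O)c(OCC=C)c1
F7 | step 5 | 6-acetyl-7-methoxy-2,2-dimethyl-2H-chromen-5-yl 2-(allyloxy)-4-(methoxymethoxy)benzoate | CC(=O)c1c(OC)cc2OC(C)(C)C=Cc2c1OC(=O)c1ccc(OCOC)cc1OCC=C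
F8 | step 5 | 1-[2-(allyloxy)-4-(methoxymethoxy)phenyl]-3-(5-hydroxy-7-methoxy-2,2-dimethyl-2H-chromen-6-yl)propane-1,3-dione | COc1cc2OC(C)(C)C=Cc2c(O)c1C(=O)CC(=O)c1ccc(OCOC)cc1OCC=C
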